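**Plan**

1. Ring locants follow the target oxolane: O1, C2 (aryl), C3 (CH2OH), C4 (carbinol side chain), C5 (CH2).
2. Cuts: first the aryl–C(carbinol) bond on C4 (aryl Grignard plus a 4-formyl oxolane); then, in one stroke, O1–C2 and C4–C5, leaving formaldehyde (O1, C5) and a cyclopropane in which C2 and C4 are bonded; last the C2–C4 and C3–C4 bonds of that cyclopropane (cinnamaldehyde plus bromomalonate).
3. Enabling feature: C2 carries a 4-oxygenated aryl group beside the ring oxygen (latent benzylic cation) and C4 carries a carbon at carboxyl level (latent malonate enolate once a second, temporary ester is added). This 1,3-donor/acceptor pair across C2–C3–C4 lets a C2–C4 cyclopropane bond open towards an aldehyde.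
4. Forward: benzylated coniferaldehyde → cyclopropane (temporary ring) → alcohol → silyl ether → (3+2) with formaldehyde closes the oxolane, the only ring of the target that is built → loss of the helper ester → aldehyde → aryl addition → desilylation → debenzylation.
5. Stereochemistry: C3 absolutely, from the prolinol-silyl-ether-catalysed cyclopropanation; C2 and C4 trans to C3 by equilibration (reversible benzylic C–O ionisation; enolisable ester); the carbinol centre by Felkin–Anh/chelate-controlled Grignard addition.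

Key step: step 5

Assumption: the (S)-prolinol silyl ether is taken to deliver the malonate to the same enal face as in its other iminium additions to β-aryl enals; if the sense were opposite, the (R)-catalyst would be used and nothing else changes.

**Step 1**
Reactants: 1 (E)-3-(4-hydroxy-3-methoxyphenyl)prop-2-enal (coniferaldehyde)
Product: 2 (E)-3-[4-(benzyloxy)-3-methoxyphenyl]prop-2-enal
Conditions: BnBr, K2CO3, DMF, 23 °C
Reagents that add atoms: benzyl bromide, BrCc1ccccc1
Why: Williamson O-alkylation of the phenoxide, the only strong nucleophile present, installs a benzyl ether that should survive the Lewis acid, base, hydride and organometallic steps, and no stereocenter is formed.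

**Step 2**
Reactants: 2 (E)-3-[4-(benzyloxy)-3-methoxyphenyl]prop-2-enal; 3 dimethyl 2-bromopropanedioate (dimethyl bromomalonate)
Product: 4 dimethyl (2S,3R)-2-[4-(benzyloxy)-3-methoxyphenyl]-3-formylcyclopropane-1,1-dicarboxylate (aryl and formyl trans)
Conditions: (S)-α,α-diphenylprolinol trimethylsilyl ether (20 mol %), 2,6-lutidine (1.1 equiv), CH2Cl2, 0 → 23 °C
Reagents that add atoms: none
Why: Organocatalytic Michael-initiated ring closure (iminium–enamine cascade), in which the bromomalonate carbon adds to the β-carbon of the iminium ion on the face away from the diphenyl(silyloxy)methyl group and the enamine then displaces bromide (3-exo-tet) with formyl and aryl trans, which fixes the formyl-bearing centre that becomes C3 of the oxolane.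

**Step 3**
Reactants: 4 dimethyl (2S,3R)-2-[4-(benzyloxy)-3-methoxyphenyl]-3-formylcyclopropane-1,1-dicarboxylate
Product: 5 dimethyl (2S,3R)-2-[4-(benzyloxy)-3-methoxyphenyl]-3-(hydroxymethyl)cyclopropane-1,1-dicarboxylate
Conditions: NaBH4, MeOH/CH2Cl2, −20 °C
Reagents that add atoms: none
Why: Chemoselective NaBH4 reduction of the aldehyde beside the malonate esters at low temperature leaves both stereocenters untouched, and the alcohol is carried on at once because it lies cis to one ester and could lactonise.

**Step 4**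
Reactants: 5 dimethyl (2S,3R)-2-[4-(benzyloxy)-3-methoxyphenyl]-3-(hydroxymethyl)cyclopropane-1,1-dicarboxylate
Product: 6 dimethyl (2S,3R)-2-[4-(benzyloxy)-3-methoxyphenyl]-3-({[tert-butyl(diphenyl)silyl]oxy}methyl)cyclopropane-1,1-dicarboxylate
Conditions: TBDPSCl, imidazole, CH2Cl2, 0 → 23 °C
Reagents that add atoms: tert-butyl(chloro)diphenylsilane, CC(C)(C)[Si](Cl)(c1ccccc1)c1ccccc1
Why: Silylation of the primary alcohol under weakly basic conditions avoids the alkoxide that would lactonise onto the cis ester, and the bulky, poorly chelating silyl ether should survive steps 5 to 8.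

**Step 5**
Reactants: 6 dimethyl (2S,3R)-2-[4-(benzyloxy)-3-methoxyphenyl]-3-({[tert-butyl(diphenyl)silyl]oxy}methyl)cyclopropane-1,1-dicarboxylate; 7 formaldehyde (charged as paraformaldehyde)
Product: 9 dimethyl (4R,5S)-5-[4-(benzyloxy)-3-methoxyphenyl]-4-({[tert-butyl(diphenyl)silyl]oxy}methyl)oxolane-3,3-dicarboxylate, via cis-oxolane diester 8 (not isolated)
Conditions: (CH2O)n (5 equiv of 7), Sn(OTf)2 (10 mol %), 4 Å MS, ClCH2CH2Cl, 23 °C; then 40 °C
Reagents that add atoms: none
Why: Sn(OTf)2 chelates the geminal diester of 6 and polarises the ring bond between the aryl-bearing carbon and the malonate carbon; the carbonyl oxygen of monomeric formaldehyde opens this bond at the benzylic carbon (SN2-like, with inversion, in an intimate ion pair), and the tin malonate enolate then attacks the O-alkylated formaldehyde carbon, so that the O1–C2 bond and the C5–C4 bond arise in one operation. The closest known reaction type is the Lewis-acid-catalysed formal (3+2) cycloaddition of 2-arylcyclopropane-1,1-diesters with aldehydes, used here with the smallest aldehyde. The oxolane ring is closed by the second bond, a 5-(enolexo)-endo-trig aldol-type attack on a cationic oxocarbenium carbon, for which the usual restriction on 5-endo closure does not hold. The only new stereocenter is C2: invertive opening of the trans-cyclopropane should first give the 2,3-cis oxolane 8, and the same Lewis acid then re-ionises the 4-benzyloxybenzylic C2–O1 bond reversibly so that the ring recloses to the more stable 2,3-trans isomer 9; C2 is thus finally set by the untouched neighbour C3 under thermodynamic control, and any share of the opening that is ionic from the start leads to the same isomer. The step needs cleavage of the aryl-carbon/malonate-carbon bond and not of the bond to the silyloxymethyl carbon, which the push–pull pair of 4-benzyloxy-3-methoxyphenyl donor and geminal diester acceptor secures, and it needs the monomeric aldehyde to be captured before it oligomerises, for which paraformaldehyde is cracked slowly by the same catalyst.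

**Step 6**
Reactants: 9 dimethyl (4R,5S)-5-[4-(benzyloxy)-3-methoxyphenyl]-4-({[tert-butyl(diphenyl)silyl]oxy}methyl)oxolane-3,3-dicarboxylate
Product: 11 methyl (3S,4R,5S)-5-[4-(benzyloxy)-3-methoxyphenyl]-4-({[tert-butyl(diphenyl)silyl]oxy}methyl)oxolane-3-carboxylate, via cis-ester epimer 10 (not isolated)
Conditions: LiCl, H2O (2 equiv), DMSO, 150 °C; then cool, NaOMe (cat.), MeOH, 23 °C
Reagents that add atoms: none
Why: Krapcho dealkoxycarbonylation (chloride demethylation, loss of CO2, protonation of the ester enolate, expected anti to the silyloxymethyl group) removes the ester that only served to activate the cyclopropane, and methoxide epimerisation of the enolisable centre C4 should then converge on the all-trans ester.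

**Step 7**
Reactants: 11 methyl (3S,4R,5S)-5-[4-(benzyloxy)-3-methoxyphenyl]-4-({[tert-butyl(diphenyl)silyl]oxy}methyl)oxolane-3-carboxylate
Product: 12 (3S,4R,5S)-5-[4-(benzyloxy)-3-methoxyphenyl]-4-({[tert-butyl(diphenyl)silyl]oxy}methyl)oxolane-3-carbaldehyde
Conditions: iBu2AlH (1.1 equiv), CH2Cl2, −78 °C; MeOH, then aq. Rochelle salt
Reagents that add atoms: none
Why: Partial reduction of the methyl ester with one equivalent of iBu2AlH at −78 °C should stop at the aluminium hemiacetal, which chelation to the ring oxygen stabilises until work-up, and the α-centre already sits in its thermodynamically preferred trans arrangement.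

**Step 8**
Reactants: 12 (3S,4R,5S)-5-[4-(benzyloxy)-3-methoxyphenyl]-4-({[tert-butyl(diphenyl)silyl]oxy}methyl)oxolane-3-carbaldehyde; 13 1-(benzyloxy)-4-bromo-2-methoxybenzene
Product: 15 (S)-[4-(benzyloxy)-3-methoxyphenyl][(3S,4R,5S)-5-[4-(benzyloxy)-3-methoxyphenyl]-4-({[tert-butyl(diphenyl)silyl]oxy}methyl)oxolan-3-yl]methanol, via aryl Grignard reagent 14 (not isolated)
Conditions: 13, Mg, THF, 23 → 40 °C; then 12, CH2Cl2/THF, −78 °C; H2O
Reagents that add atoms: none
Why: Grignard 1,2-addition to the aldehyde under Felkin–Anh control, reinforced by a six-membered Mg chelate between the carbonyl oxygen and O1, in which the aryl group attacks anti to the more substituted ring carbon C3 and should give the (S)-carbinol.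

**Step 9**
Reactants: 15 (S)-[4-(benzyloxy)-3-methoxyphenyl][(3S,4R,5S)-5-[4-(benzyloxy)-3-methoxyphenyl]-4-({[tert-butyl(diphenyl)silyl]oxy}methyl)oxolan-3-yl]methanol
Product: 16 (S)-[4-(benzyloxy)-3-methoxyphenyl][(3S,4R,5S)-5-[4-(benzyloxy)-3-methoxyphenyl]-4-(hydroxymethyl)oxolan-3-yl]methanol
Conditions: Bu4NF, THF, 23 °C
Reagents that add atoms: none
Why: Fluoride cleavage of the silyl ether is done while both phenols are still benzylated, so that no phenoxide and hence no quinone methide can form from the 4-oxygenated benzylic alcohol.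

**Step 10**
Reactants: 16 (S)-[4-(benzyloxy)-3-methoxyphenyl][(3S,4R,5S)-5-[4-(benzyloxy)-3-methoxyphenyl]-4-(hydroxymethyl)oxolan-3-yl]methanol
Product: 17 4-[(2S,3R,4S)-4-[(S)-hydroxy(4-hydroxy-3-methoxyphenyl)methyl]-3-(hydroxymethyl)oxolan-2-yl]-2-methoxyphenol
Conditions: H2 (1 atm), 10% Pd/C, EtOAc/MeOH, 23 °C, stopped at full conversion
Reagents that add atoms: none
Why: Hydrogenolysis of the two aryl benzyl ethers under neutral conditions should be much faster than cleavage of the benzylic C–O bonds of the oxolane and the carbinol, so all four stereocenters are kept.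

**Compound list**

1 | (E)-3-(4-hydroxy-3-methoxyphenyl)prop-2-enal (coniferaldehyde) | COc1cc(/C=C/C=O)ccc1O | starting material
2 | (E)-3-[4-(benzyloxy)-3-methoxyphenyl]prop-2-enal | COc1cc(/C=C/C=O)ccc1OCc1ccccc1 | intermediate
3 | dimethyl 2-bromopropanedioate | COC(=O)C(Br)C(=O)OC | starting material
4 | dimethyl (2S,3R)-2-[4-(benzyloxy)-3-methoxyphenyl]-3-formylcyclopropane-1,1-dicarboxylate | COC(=O)C1(C(=O)OC)[C@H](c2ccc(OCc3ccccc3)c(OC)c2)[C@H]1C=O | intermediate
5 | dimethyl (2S,3R)-2-[4-(benzyloxy)-3-methoxyphenyl]-3-(hydroxymethyl)cyclopropane-1,1-dicarboxylate | COC(=O)C1(C(=O)OC)[C@H](c2ccc(OCc3ccccc3)c(OC)c2)[C@H]1CO | intermediate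
6 | dimethyl (2S,3R)-2-[4-(benzyloxy)-3-methoxyphenyl]-3-({[tert-butyl(diphenyl)silyl]oxy}methyl)cyclopropane-1,1-dicarboxylate | COC(=O)C1(C(=O)OC)[C@H](c2ccc(OCc3ccccc3)c(OC)c2)[C@H]1CO[Si](c4ccccc4)(c5ccccc5)C(C)(C)C | intermediate
7 | formaldehyde (charged as paraformaldehyde) | C=O | starting material
8 | dimethyl (4R,5R)-5-[4-(benzyloxy)-3-methoxyphenyl]-4-({[tert-butyl(diphenyl)silyl]oxy}methyl)oxolane-3,3-dicarboxylate (aryl and silyloxymethyl cis; kinetic epimer, not isolated) | COC(=O)C1(C(=O)OC)CO[C@@H](c2ccc(OCc3ccccc3)c(OC)c2)[C@H]1CO[Si](c4ccccc4)(c5ccccc5)C(C)(C)C | intermediate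
9 | dimethyl (4R,5S)-5-[4-(benzyloxy)-3-methoxyphenyl]-4-({[tert-butyl(diphenyl)silyl]oxy}methyl)oxolane-3,3-dicarboxylate (aryl and silyloxymethyl trans) | COC(=O)C1(C(=O)OC)CO[C@H](c2ccc(OCc3ccccc3)c(OC)c2)[C@H]1CO[Si](c4ccccc4)(c5ccccc5)C(C)(C)C | intermediate
10 | methyl (3R,4R,5S)-5-[4-(benzyloxy)-3-methoxyphenyl]-4-({[tert-butyl(diphenyl)silyl]oxy}methyl)oxolane-3-carboxylate (ester cis to silyloxymethyl; kinetic epimer, not isolated) | COC(=O)[C@H]1CO[C@H](c2ccc(OCc3ccccc3)c(OC)c2)[C@H]1CO[Si](c4ccccc4)(c5ccccc5)C(C)(C)C | intermediate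
11 | methyl (3S,4R,5S)-5-[4-(benzyloxy)-3-methoxyphenyl]-4-({[tert-butyl(diphenyl)silyl]oxy}methyl)oxolane-3-carboxylate (all-trans) | COC(=O)[C@@H]1CO[C@H](c2ccc(OCc3ccccc3)c(OC)c2)[C@H]1CO[Si](c4ccccc4)(c5ccccc5)C(C)(C)C | intermediate
12 | (3S,4R,5S)-5-[4-(benzyloxy)-3-methoxyphenyl]-4-({[tert-butyl(diphenyl)silyl]oxy}methyl)oxolane-3-carbaldehyde | O=C[C@@H]1CO[C@H](c2ccc(OCc3ccccc3)c(OC)c2)[C@H]1CO[Si](c4ccccc4)(c5ccccc5)C(C)(C)C | intermediate
13 | 1-(benzyloxy)-4-bromo-2-methoxybenzene | COc1cc(Br)ccc1OCc1ccccc1 | starting material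
14 | [4-(benzyloxy)-3-methoxyphenyl]magnesium bromide (not isolated) | COc1cc([Mg]Br)ccc1OCc1ccccc1 | intermediate
15 | (S)-[4-(benzyloxy)-3-methoxyphenyl][(3S,4R,5S)-5-[4-(benzyloxy)-3-methoxyphenyl]-4-({[tert-butyl(diphenyl)silyl]oxy}methyl)oxolan-3-yl]methanol | COc1cc([C@@H](O)[C@@H]2CO[C@H](c3ccc(OCc4ccccc4)c(OC)c3)[C@H]2CO[Si](c5ccccc5)(c6ccccc6)C(C)(C)C)ccc1OCc7ccccc7 | intermediate
16 | (S)-[4-(benzyloxy)-3-methoxyphenyl][(3S,4R,5S)-5-[4-(benzyloxy)-3-methoxyphenyl]-4-(hydroxymethyl)oxolan-3-yl]methanol | COc1cc([C@@H](O)[C@@H]2CO[C@H](c3ccc(OCc4ccccc4)c(OC)c3)[C@H]2CO)ccc1OCc5ccccc5 | intermediate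
17 | 4-[(2S,3R,4S)-4-[(S)-hydroxy(4-hydroxy-3-methoxyphenyl)methyl]-3-(hydroxymethyl)oxolan-2-yl]-2-methoxyphenol | COc1cc([C@@H](O)[C@@H]2CO[C@H](c3ccc(O)c(OC)c3)[C@H]2CO)ccc1O | target

**Count and risks**

Total: 10 steps. Longest linear sequence: 10 steps (1 → 17); compounds 3, 7 and 13 enter as purchased.

Steps most likely to fail:

Step 5. Formaldehyde may oligomerise or insert twice before ring closure, the electron-rich rings may undergo Friedel–Crafts hydroxymethylation, the benzylic cation may lose a proton during the equilibration, or the equilibration at C2 may stay incomplete. Fallback, from 6 back to 9 by known reactions: Sc(OTf)3-catalysed methanolysis of the cyclopropane at the benzylic carbon would give dimethyl 2-[(2R)-1-[4-(benzyloxy)-3-methoxyphenyl]-3-{[tert-butyl(diphenyl)silyl]oxy}-1-methoxypropan-2-yl]propanedioate F1 (either configuration at the methoxy carbon serves). Base-catalysed hydroxymethylation of its malonate C–H with paraformaldehyde (K2CO3, THF) would give dimethyl 2-[(2R)-1-[4-(benzyloxy)-3-methoxyphenyl]-3-{[tert-butyl(diphenyl)silyl]oxy}-1-methoxypropan-2-yl]-2-(hydroxymethyl)propanedioate F2. BF3·OEt2 in CH2Cl2 would then ionise the benzylic methyl ether and the primary hydroxyl would capture the cation, closing the oxolane under thermodynamic control to 9.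

Step 8. The facial selectivity of the aryl addition may be poor, or the aldehyde may be enolised by the Grignard reagent. Fallback, from 11 back to 15, with the carbinol centre set by a reagent: MeNHOMe·HCl/iPrMgCl (THF, −20 °C) would convert the ester into (3S,4R,5S)-5-[4-(benzyloxy)-3-methoxyphenyl]-4-({[tert-butyl(diphenyl)silyl]oxy}methyl)-N-methoxy-N-methyloxolane-3-carboxamide F3. Grignard reagent 14 would turn this into [4-(benzyloxy)-3-methoxyphenyl][(3S,4R,5S)-5-[4-(benzyloxy)-3-methoxyphenyl]-4-({[tert-butyl(diphenyl)silyl]oxy}methyl)oxolan-3-yl]methanone F4. Corey–Bakshi–Shibata reduction with the 2-methyl-oxazaborolidine, whose handedness is selected for the (S)-carbinol, and BH3·SMe2 (THF, −20 °C, aryl as the large group) should then give 15. Because the ketone's own Felkin preference opposes the catalyst here, this is held in reserve.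

Step 6. The ester enolate may expel the ring oxygen (ring opening), the silyl ether may be lost at 150 °C with lactonisation of the cis epimer, or the epimerisation at C4 may not converge. Fallback, from 9 back to 11 in two milder stages: LiOH (1 equiv, THF/H2O, 0 °C) would give the half-ester (4R,5S)-5-[4-(benzyloxy)-3-methoxyphenyl]-4-({[tert-butyl(diphenyl)silyl]oxy}methyl)-3-(methoxycarbonyl)oxolane-3-carboxylic acid F5 (configuration at the quaternary carbon immaterial). Decarboxylation through the enol in toluene/pyridine at 100 °C, followed by the same NaOMe equilibration, should give 11.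

**Further compounds**

F1 | step 5 | dimethyl 2-[(2R)-1-[4-(benzyloxy)-3-methoxyphenyl]-3-{[tert-butyl(diphenyl)silyl]oxy}-1-methoxypropan-2-yl]propanedioate (methoxy carbon as either epimer) | COC(=O)C(C(=O)OC)[C@H](CO[Si](c1ccccc1)(c2ccccc2)C(C)(C)C)C(OC)c3ccc(OCc4ccccc4)c(OC)c3
F2 | step 5 | dimethyl 2-[(2R)-1-[4-(benzyloxy)-3-methoxyphenyl]-3-{[tert-butyl(diphenyl)silyl]oxy}-1-methoxypropan-2-yl]-2-(hydroxymethyl)propanedioate (methoxy carbon as either epimer) | COC(=O)C(CO)(C(=O)OC)[C@H](CO[Si](c1ccccc1)(c2ccccc2)C(C)(C)C)C(OC)c3ccc(OCc4ccccc4)c(OC)c3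
F3 | step 8 | (3S,4R,5S)-5-[4-(benzyloxy)-3-methoxyphenyl]-4-({[tert-butyl(diphenyl)silyl]oxy}methyl)-N-methoxy-N-methyloxolane-3-carboxamide | CON(C)C(=O)[C@@H]1CO[C@H](c2ccc(OCc3ccccc3)c(OC)c2)[C@H]1CO[Si](c4ccccc4)(c5ccccc5)C(C)(C)C
F4 | step 8 | [4-(benzyloxy)-3-methoxyphenyl][(3S,4R,5S)-5-[4-(benzyloxy)-3-methoxyphenyl]-4-({[tert-butyl(diphenyl)silyl]oxy}methyl)oxolan-3-yl]methanone | COc1cc(C(=O)[C@@H]2CO[C@H](c3ccc(OCc4ccccc4)c(OC)c3)[C@H]2CO[Si](c5ccccc5)(c6ccccc6)C(C)(C)C)ccc1OCc7ccccc7
F5 | step 6 | (4R,5S)-5-[4-(benzyloxy)-3-methoxyphenyl]-4-({[tert-butyl(diphenyl)silyl]oxy}methyl)-3-(methoxycarbonyl)oxolane-3-carboxylic acid (quaternary carbon as either epimer) | COC(=O)C1(C(O)=O)CO[C@H](c2ccc(OCc3ccccc3)c(OC)c2)[C@H]1CO[Si](c4ccccc4)(c5ccccc5)C(C)(C)C
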